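**Retrosynthetic overview**

1. The target's only ring, the γ-lactone, is formed last: strain-driven acyl-transfer ring expansion of a cis-β-lactone that carries a 1-carboxyvinyl group on C-3 (acid unmasked from its tert-butyl ester).
2. The cis-β-lactone comes from carbonylative ring expansion of a (2R,3R)-trans-2-(oxiranyl)acrylate. CO enters at the allylic carbon with inversion (sets C-3 of the target); the chain-bearing carbon keeps its configuration (C-2 of the target).
3. The epoxide comes from chiral sulfonium-ylide epoxidation of 14-oxotetradecyl acetate with the ylide from tert-butyl 2-(bromomethyl)acrylate.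
4. The aldehyde comes from linear hydroformylation of tridec-12-enyl acetate, itself made by copper-catalysed C7 + C6 Grignard coupling of 7-bromohept-1-ene with 6-bromohexan-1-ol, acetylated in the same pot.
5. Ring order: oxirane (3 atoms) → oxetan-2-one (4) → oxolan-2-one (5).

Assumption: the target is the (2R,3S)-trans acid (oxolane numbering: O1, C2 bears the chain, C3 bears CO2H), and the sense of induction of the chiral sulfide in step 3 is taken by analogy with its benzyl- and methallyl-ylide epoxidations ((2R,5R)-sulfide gives (S,S)-epoxides); if the sense proves reversed, the enantiomeric sulfide is used.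

**Step 1**
Reactants: 1 6-bromohexan-1-ol; 2 7-bromohept-1-ene
Product: 6 tridec-12-en-1-yl acetate, via hept-6-en-1-ylmagnesium bromide 3 (not isolated), via chloromagnesium 6-bromohexan-1-olate 4 (not isolated), via chloromagnesium tridec-12-en-1-olate 5 (not isolated)
Conditions: 2, Mg, THF, 40 °C (gives 3); 1, MeMgCl (1.0 equiv), THF, −20 °C (gives 4); then 3 (1.3 equiv), Li2CuCl4 (3 mol%), NMP (4 equiv), THF, 0 °C to rt; then Ac2O (3 equiv), 0 °C to rt
Reagents that add atoms: acetic anhydride, CC(=O)OC(C)=O
Why: Kochi-type copper-catalysed alkyl–alkyl Grignard cross-coupling joins the C7 and C6 pieces at the primary bromide while the hydroxyl is masked as its magnesium alkoxide 4, and the coupled alkoxide 5 is O-acetylated directly by Ac2O on quench; no stereocentre is formed.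

**Step 2**
Reactants: 6 tridec-12-en-1-yl acetate
Product: 7 14-oxotetradecyl acetate
Conditions: Rh(acac)(CO)2 (0.5 mol%), Xantphos (2 mol%), CO/H2 (1:1, 20 bar), toluene, 80 °C
Reagents that add atoms: carbon monoxide, [C-]#[O+]
Why: Rh/Xantphos hydroformylation of a terminal alkene is strongly linear-selective and adds the fourteenth chain carbon as the aldehyde without touching the acetate; it is an atom-economic addition with no co-product and no stereocentre.

**Step 3**
Reactants: 7 14-oxotetradecyl acetate; 8 tert-butyl 2-(bromomethyl)prop-2-enoate (the tert-butyl group is the acid protecting group, removed in step 5)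
Product: 10 tert-butyl 2-[(2R,3R)-3-(13-acetoxytridecyl)oxiran-2-yl]prop-2-enoate, via 1-[2-(tert-butoxycarbonyl)allyl]-(2S,5S)-2,5-dimethylthiolanium bromide 9 (not isolated)
Conditions: (2S,5S)-2,5-dimethylthiolane (1.1 equiv), 8, MeCN, rt; then 7, Cs2CO3 (1.5 equiv), MeCN, 0 °C to rt
Reagents that add atoms: none
Why: Chiral-sulfide-mediated Johnson–Corey–Chaykovsky epoxidation, in which salt 9 is deprotonated by the carbonate to a semi-stabilised 2-substituted allyl ylide that adds to 7 through the anti-betaine and closes to the trans-epoxide, the C2-symmetric thiolane fixing the ylide face so that both new stereocentres are set together as (2R,3R), while the mild solid base spares the acetate and the tert-butyl ester.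

**Step 4**
Reactants: 10 tert-butyl 2-[(2R,3R)-3-(13-acetoxytridecyl)oxiran-2-yl]prop-2-enoate
Product: 11 tert-butyl 2-[(2R,3S)-2-(13-acetoxytridecyl)-4-oxooxetan-3-yl]prop-2-enoate (cis-β-lactone)
Conditions: [(salph)Al(THF)2][Co(CO)4] (5 mol%; salph = N,N′-1,2-phenylenebis(3,5-di-tert-butylsalicylideneiminate)), CO (60 bar), DME, 50 °C
Reagents that add atoms: carbon monoxide, [C-]#[O+]
Why: Proposed new method: ring-expanding carbonylation of a 2-(oxiranyl)acrylate with CO insertion at the allylic ring carbon — the aluminium cation binds the epoxide oxygen, [Co(CO)4]− opens the activated C–O bond by backside SN2 attack at the allylic carbon (favoured by overlap with the acrylate π* and not diverted to ionisation because a 2-alkoxycarbonylallyl cation is destabilised), CO migratory insertion with retention and closure of the aluminium alkoxide onto the acylcobalt then give the β-lactone, so the acrylate-bearing carbon is set by inversion (R to S) while the chain-bearing carbon keeps R, which makes the lactone cis; the closest known reaction type is the Lewis acid/tetracarbonylcobaltate carbonylative ring expansion of alkyl-substituted trans-epoxides to cis-β-lactones, not yet shown on acrylate-type vinyl epoxides or with electronically (allylic) governed regiochemistry, and as an addition it has no co-product.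

**Step 5**
Reactants: 11 tert-butyl 2-[(2R,3S)-2-(13-acetoxytridecyl)-4-oxooxetan-3-yl]prop-2-enoate
Product: 14 (2R,3S)-2-(13-acetoxytridecyl)-4-methylidene-5-oxooxolane-3-carboxylic acid (CNP0178400.1), via 2-[(2R,3S)-2-(13-acetoxytridecyl)-4-oxooxetan-3-yl]prop-2-enoic acid 12 (not isolated), via (3S)-3-[(1R)-14-acetoxy-1-hydroxytetradecyl]-4-methylideneoxolane-2,5-dione 13 (not isolated)
Conditions: TFA/CH2Cl2 (1:1), 0 °C to rt; then toluene, 50 °C
Reagents that add atoms: none
Why: tert-Butyl ester acidolysis frees acrylic acid 12, whose carboxyl adds to the protonated, strained β-lactone carbonyl to give the five-membered mixed anhydride 13, and the liberated hydroxyl recloses on the conjugated anhydride carbonyl (translactonisation, an O-to-O acyl-transfer ring expansion driven by loss of four-membered ring strain); no bond to either stereocentre is broken, so the cis-β-lactone (3S,4R) maps onto the trans-(2R,3S) γ-lactone acid, and the acid medium leaves the acetate and the exocyclic alkene in place.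

**Compound list**

1 | 6-bromohexan-1-ol | OCCCCCCBr | starting material
2 | 7-bromohept-1-ene | C=CCCCCCBr | starting material
3 | hept-6-en-1-ylmagnesium bromide | C=CCCCCC[Mg]Br | intermediate
4 | chloromagnesium 6-bromohexan-1-olate | BrCCCCCCO[Mg]Cl | intermediate
5 | chloromagnesium tridec-12-en-1-olate | C=CCCCCCCCCCCCO[Mg]Cl | intermediate
6 | tridec-12-en-1-yl acetate | C=CCCCCCCCCCCCOC(C)=O | intermediate
7 | 14-oxotetradecyl acetate | CC(=O)OCCCCCCCCCCCCCC=O | intermediate
8 | tert-butyl 2-(bromomethyl)prop-2-enoate | C=C(CBr)C(=O)OC(C)(C)C | starting material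
9 | 1-[2-(tert-butoxycarbonyl)allyl]-(2S,5S)-2,5-dimethylthiolanium bromide | C[C@H]1CC[C@H](C)[S+]1CC(=C)C(=O)OC(C)(C)C.[Br-] | intermediate
10 | tert-butyl 2-[(2R,3R)-3-(13-acetoxytridecyl)oxiran-2-yl]prop-2-enoate | CC(=O)OCCCCCCCCCCCCC[C@H]1O[C@@H]1C(=C)C(=O)OC(C)(C)C | intermediate
11 | tert-butyl 2-[(2R,3S)-2-(13-acetoxytridecyl)-4-oxooxetan-3-yl]prop-2-enoate | CC(=O)OCCCCCCCCCCCCC[C@H]1OC(=O)[C@H]1C(=C)C(=O)OC(C)(C)C | intermediate
12 | 2-[(2R,3S)-2-(13-acetoxytridecyl)-4-oxooxetan-3-yl]prop-2-enoic acid | CC(=O)OCCCCCCCCCCCCC[C@H]1OC(=O)[C@H]1C(=C)C(=O)O | intermediate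
13 | (3S)-3-[(1R)-14-acetoxy-1-hydroxytetradecyl]-4-methylideneoxolane-2,5-dione | CC(=O)OCCCCCCCCCCCCC[C@@H](O)[C@H]1C(=O)OC(=O)C1=C | intermediate
14 | (2R,3S)-2-(13-acetoxytridecyl)-4-methylidene-5-oxooxolane-3-carboxylic acid | C=C1C(=O)O[C@H](CCCCCCCCCCCCCOC(C)=O)[C@H]1C(=O)O | target

**Totals**

Total step count: 5. Longest linear sequence: 5 steps (1 and 2 → 6 → 7 → 10 → 11 → 14).

**Steps most likely to fail**

Step 3 (ylide epoxidation). Risks: enantioselectivity with this sulfide is expected near 85–90% ee (14 is a crystalline acid, so recrystallisation is planned). The trans:cis ratio with an unbranched aldehyde may be moderate, and 7 can self-condense under base. The fallback sets out from 7 and comes back at 10. Takai–Utimoto borylation of 7 (CrCl2, Cl2CHB(pin), LiI, THF) gives (E)-15-(4,4,5,5-tetramethyl-1,3,2-dioxaborolan-2-yl)pentadec-14-en-1-yl acetate F1. Suzuki–Miyaura coupling of F1 with tert-butyl 2-bromoacrylate (Pd(PPh3)4, K3PO4, THF/H2O) gives tert-butyl (3E)-17-acetoxy-2-methylideneheptadec-3-enoate F2. Shi epoxidation (D-fructose-derived ketone, KHSO5, K2CO3 buffer, MeCN/dimethoxymethane, 0 °C) then oxidises only the electron-rich trans-disubstituted alkene, giving the (R,R)-epoxide 10.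

Step 4 (the proposed carbonylative ring expansion). Risks: SN2′ attack of the cobaltate at the acrylate CH2 (allylcobalt, then the six-membered unsaturated lactone), attack at the chain-bearing carbon, epoxide-to-ketone isomerisation, or alkene migration in 11. The fallback uses known chemistry, sets out from 7 and comes back at 14.
- (S)-4-Benzyl-1,3-oxazolidin-2-one is acylated (BuLi, methyl 4-chloro-4-oxobutanoate, THF, −78 °C) to methyl 4-[(4S)-4-benzyl-2-oxo-1,3-oxazolidin-3-yl]-4-oxobutanoate F3.
- Evans syn-aldol of F3 (Bu2BOTf, iPr2NEt, CH2Cl2, −78 °C) with 7, lactonising on acidic work-up, gives (4S)-3-{[(2R,3S)-2-(13-acetoxytridecyl)-5-oxooxolan-3-yl]carbonyl}-4-benzyl-1,3-oxazolidin-2-one F4.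
- LiOH/H2O2 (THF/H2O, 0 °C to rt) removes the auxiliary and the acetate, giving (2R,3S)-2-(13-hydroxytridecyl)-5-oxooxolane-3-carboxylic acid F5.
- Stiles carboxylation (MeOMgOCO2Me, DMF, 135 °C) gives (2R,3S)-2-(13-hydroxytridecyl)-5-oxooxolane-3,4-dicarboxylic acid F6.
- Decarboxylative Mannich methylenation (HCHO, N-methylaniline, NaOAc, AcOH) gives (2R,3S)-2-(13-hydroxytridecyl)-4-methylidene-5-oxooxolane-3-carboxylic acid F7.
- Acetylation of the primary alcohol (Ac2O, pyridine, 0 °C) gives 14.

Step 5 (acidolysis and acyl-transfer ring expansion). Risks: the transfer may stall at 12, or acid may move the exocyclic alkene. The fallback sets out from 11 and comes back at 14. Hydroperoxide hydrolysis of the strained lactone alone (LiOH, H2O2, THF/H2O, 0 °C, then Na2SO3) gives (2S,3R)-16-acetoxy-2-[3-(tert-butoxy)-3-oxoprop-1-en-2-yl]-3-hydroxyhexadecanoic acid F8. TFA/CH2Cl2 at rt then cleaves the tert-butyl ester of F8 and closes the γ-hydroxy acid to 14 by ordinary lactonisation.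

**Further compounds**

F1 | step 3 | (E)-15-(4,4,5,5-tetramethyl-1,3,2-dioxaborolan-2-yl)pentadec-14-en-1-yl acetate | CC(=O)OCCCCCCCCCCCCC/C=C/B1OC(C)(C)C(C)(C)O1
F2 | step 3 | tert-butyl (3E)-17-acetoxy-2-methylideneheptadec-3-enoate | CC(=O)OCCCCCCCCCCCCC/C=C/C(=C)C(=O)OC(C)(C)C
F3 | step 4 | methyl 4-[(4S)-4-benzyl-2-oxo-1,3-oxazolidin-3-yl]-4-oxobutanoate | COC(=O)CCC(=O)N1[C@@H](Cc2ccccc2)COC1=O
F4 | step 4 | (4S)-3-{[(2R,3S)-2-(13-acetoxytridecyl)-5-oxooxolan-3-yl]carbonyl}-4-benzyl-1,3-oxazolidin-2-one | CC(=O)OCCCCCCCCCCCCC[C@H]1OC(=O)C[C@@H]1C(=O)N2[C@@H](Cc3ccccc3)COC2=O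
F5 | step 4 | (2R,3S)-2-(13-hydroxytridecyl)-5-oxooxolane-3-carboxylic acid | OCCCCCCCCCCCCC[C@H]1OC(=O)C[C@@H]1C(=O)O
F6 | step 4 | (2R,3S)-2-(13-hydroxytridecyl)-5-oxooxolane-3,4-dicarboxylic acid (C-4 epimers) | OCCCCCCCCCCCCC[C@H]1OC(=O)C(C(=O)O)[C@@H]1C(=O)O
F7 | step 4 | (2R,3S)-2-(13-hydroxytridecyl)-4-methylidene-5-oxooxolane-3-carboxylic acid | OCCCCCCCCCCCCC[C@H]1OC(=O)C(=C)[C@@H]1C(=O)O
F8 | step 5 | (2S,3R)-16-acetoxy-2-[3-(tert-butoxy)-3-oxoprop-1-en-2-yl]-3-hydroxyhexadecanoic acid | CC(=O)OCCCCCCCCCCCCC[C@@H](O)[C@@H](C(=O)O)C(=C)C(=O)OC(C)(C)C
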